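**Plan**

- Target numbering (spiro[5.5]undecane): ring A = C1(Me)=C2H–C3H(OH)–C4H(Br)–C5(Me)2–C6(spiro); ring B = C6–C7H2–C8(Br)=C9(Me)–C10H2–C11H2.
- Retrosynthesis: invert C3–O and remove Br at C4 (gives enone 17); cut ring A at C4–C5 (tertiary cation at C5 plus enol carbon C4 of a methyl ketone) and regenerate C1=C2 by β-elimination of a carbinol; then cut C1–C2 (allyl Grignard), C1–Me (MeLi on a nitrile), C9–Me (Negishi), C8–Br (α-bromination) and C5–C6 (nitrile aldol with acetone).
- Forward: ring B first, from a commercial 4-cyanocyclohexanone ketal; then the C1–C4 chain is grown on the nitrile carbon; ring A closes last through the C4–C5 bond; the bromohydrin is adjusted at the end.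
- Enabling feature: C5 is a fully substituted, ionisable carbon held 1,6 to C4 by C6–C1–C2–C3. C4 is the α-methyl carbon of a C3 ketone, i.e. an enol carbon. The only other π-bond, the tetrasubstituted bromoalkene C8=C9, is deactivated.
- Stereochemistry: C6 comes from enantioselective deprotonation of a prochiral 4,4-disubstituted cyclohexanone (the α-carbon that is brominated becomes C8). C4 is set by thermodynamic equilibration of the α'-bromo ketone (equatorial Br). C3 is set by hydride attack anti to the axial C5 methyl, then Mitsunobu inversion to the trans-diequatorial bromohydrin.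

Key step: step 10

Remark: the sense of the enantioselective deprotonation in step 4 is assigned by analogy with 4-tert-butylcyclohexanone (bulky equatorial group; the (R,R)-amide is expected to give the S enol ether); if the analogy does not hold, the (S,S)-amide is used instead.

**Route**

Step 1
Reactants: 1 1,4-dioxaspiro[4.5]decane-8-carbonitrile; 2 acetone
Product: 3 8-(2-hydroxypropan-2-yl)-1,4-dioxaspiro[4.5]decane-8-carbonitrile
Conditions: LiN(iPr)2 (LDA), THF, −78 °C; acetone, −78 °C; AcOH quench at −78 °C
Reagents that add atoms: none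
Why: Nitrile aldol-type addition, in which the tertiary nitrile-stabilised carbanion adds to the acetone carbonyl and the cold acidic quench prevents retro-addition; the new quaternary carbon is not yet stereogenic because the ring is still symmetric.

Step 2
Reactants: 3 8-(2-hydroxypropan-2-yl)-1,4-dioxaspiro[4.5]decane-8-carbonitrile
Product: 4 8-(2-methoxypropan-2-yl)-1,4-dioxaspiro[4.5]decane-8-carbonitrile
Conditions: MeOTf, 2,6-di-tert-butyl-4-methylpyridine, CH2Cl2, 23 °C
Reagents that add atoms: methyl trifluoromethanesulfonate, COS(=O)(=O)C(F)(F)F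
Why: O-Methylation of the hindered tertiary alcohol under non-basic conditions avoids the alkoxide and hence retro-addition, and the resulting tert-alkyl methyl ether is inert to the bases and organometallics of steps 4 to 9 while serving as the latent cation of step 10.

Step 3
Reactants: 4 8-(2-methoxypropan-2-yl)-1,4-dioxaspiro[4.5]decane-8-carbonitrile
Product: 5 1-(2-methoxypropan-2-yl)-4-oxocyclohexane-1-carbonitrile
Conditions: 2 M HCl, THF, 23 °C
Reagents that add atoms: water, O
Why: Acid-catalysed ketal hydrolysis, which the nitrile and the tertiary methyl ether should survive at room temperature; the product is achiral.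

Step 4
Reactants: 5 1-(2-methoxypropan-2-yl)-4-oxocyclohexane-1-carbonitrile
Product: 7 (1S,3R)-3-bromo-1-(2-methoxypropan-2-yl)-4-oxocyclohexane-1-carbonitrile, via silyl enol ether 6 (not isolated)
Conditions: lithium (R,R)-bis(1-phenylethyl)amide, LiCl, Me3SiCl (in situ quench), THF, −100 °C; then N-bromosuccinimide, NaHCO3, THF, −78 °C
Reagents that add atoms: N-bromosuccinimide, O=C1CCC(=O)N1Br; chlorotrimethylsilane, C[Si](C)(C)Cl (silyl group present only in 6)
Why: Enantioselective deprotonation of a conformationally locked prochiral ketone (2-methoxypropan-2-yl equatorial, nitrile axial) by a chiral lithium amide, followed by α-bromination of the silyl enol ether; the choice between the two enantiotopic α-methylene groups makes C-1 stereogenic (expected 1S), while the C-3 bromide (expected axial) is of no consequence because that carbon becomes sp2 in step 5.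

Step 5
Reactants: 7 (1S,3R)-3-bromo-1-(2-methoxypropan-2-yl)-4-oxocyclohexane-1-carbonitrile
Product: 8 (4S)-2-bromo-4-cyano-4-(2-methoxypropan-2-yl)cyclohex-1-en-1-yl trifluoromethanesulfonate
Conditions: LiN(SiMe3)2, THF, −78 °C; then N-(5-chloropyridin-2-yl)bis(trifluoromethanesulfonimide), −78 → 0 °C
Reagents that add atoms: N-(5-chloropyridin-2-yl)bis(trifluoromethanesulfonimide), FC(F)(F)S(=O)(=O)N(c1ccc(Cl)cn1)S(=O)(=O)C(F)(F)F
Why: Enol triflate formation through the bromo enolate, since the hydrogen geminal to bromine is the most acidic α-hydrogen (the site removed in Darzens reactions of α-halo ketones) and this enolate cannot undergo Favorskii closure; the quaternary stereocentre is untouched.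

Step 6
Reactants: 8 (4S)-2-bromo-4-cyano-4-(2-methoxypropan-2-yl)cyclohex-1-en-1-yl trifluoromethanesulfonate
Product: 9 (1S)-3-bromo-1-(2-methoxypropan-2-yl)-4-methylcyclohex-3-ene-1-carbonitrile
Conditions: MeZnCl, Pd(PPh3)4 (5 mol %), THF, 0 → 23 °C
Reagents that add atoms: methylzinc chloride, C[Zn]Cl
Why: Negishi coupling, in which Pd(PPh3)4 should insert into the alkenyl C–OTf bond faster than into the alkenyl C–Br bond, so that methyl replaces the triflate and the vicinal bromide is kept; the nitrile and the ether tolerate the organozinc.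

Step 7
Reactants: 9 (1S)-3-bromo-1-(2-methoxypropan-2-yl)-4-methylcyclohex-3-ene-1-carbonitrile
Product: 11 1-[(1R)-3-bromo-1-(2-methoxypropan-2-yl)-4-methylcyclohex-3-en-1-yl]ethan-1-one, via lithio ketimine 10 (not isolated)
Conditions: MeLi, Et2O, 0 → 23 °C; then 1 M HCl, 23 °C
Reagents that add atoms: methyllithium, [Li]C; water, O
Why: Organolithium addition to the hindered but sterically slim nitrile stops at the N-lithio ketimine, which is hydrolysed to the methyl ketone; MeLi is a poor partner for bromine–lithium exchange with the tetrasubstituted alkenyl bromide (the descriptor changes to R only because acetyl outranks the ether-bearing carbon).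

Step 8
Reactants: 11 1-[(1R)-3-bromo-1-(2-methoxypropan-2-yl)-4-methylcyclohex-3-en-1-yl]ethan-1-one; 12 2-methylallylmagnesium chloride
Product: 13 2-[(1S)-3-bromo-1-(2-methoxypropan-2-yl)-4-methylcyclohex-3-en-1-yl]-4-methylpent-4-en-2-ol (both C-2 epimers)
Conditions: THF, −78 → 0 °C; sat. aq. NH4Cl
Reagents that add atoms: none
Why: Grignard 1,2-addition, since allylic Grignard reagents add through a cyclic six-membered transition state even to very hindered enolisable ketones; the new carbinol centre forms as an epimer mixture that does not matter because this carbon becomes sp2 in step 10.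

Step 9
Reactants: 13 2-[(1S)-3-bromo-1-(2-methoxypropan-2-yl)-4-methylcyclohex-3-en-1-yl]-4-methylpent-4-en-2-ol
Product: 14 4-[(1S)-3-bromo-1-(2-methoxypropan-2-yl)-4-methylcyclohex-3-en-1-yl]-4-hydroxypentan-2-one (both C-4 epimers)
Conditions: OsO4 (2 mol %), NaIO4, 2,6-lutidine, 1,4-dioxane/H2O, 23 °C
Reagents that add atoms: sodium periodate, [Na+].[O-]I(=O)(=O)=O
Why: Lemieux–Johnson oxidative cleavage, in which OsO4 dihydroxylates the electron-rich 1,1-disubstituted alkene far faster than the tetrasubstituted, bromine-deactivated ring alkene and NaIO4 cleaves the diol to the methyl ketone.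

Step 10
Reactants: 14 4-[(1S)-3-bromo-1-(2-methoxypropan-2-yl)-4-methylcyclohex-3-en-1-yl]-4-hydroxypentan-2-one
Product: 17 (6R)-8-bromo-1,5,5,9-tetramethylspiro[5.5]undeca-1,8-dien-3-one, via bis-silyl ether 15 (not isolated), via silyloxy ketone 16 (not isolated)
Conditions: Me3SiCl (excess), LiN(iPr)2 (2.4 equiv), THF, −78 → 0 °C (in situ quench); pentane filtration; then TiCl4, CH2Cl2, −78 → 0 °C; then 1 M HCl, THF, 23 °C
Reagents that add atoms: chlorotrimethylsilane, C[Si](C)(C)Cl (silyl groups present only in 15 and 16)
Why: In situ silylation gives the kinetic terminal silyl enol ether (the methyl is deprotonated, the neopentyl-like CH2 is not) and caps the tertiary alcohol; TiCl4 then binds the most Lewis-basic oxygen, the methyl ether, and ionises it to the tertiary cation at the CMe2 carbon, which is captured by the terminal enol carbon through a chair-like six-membered transition state to form the C-4–C-5 bond of 17 next to the spiro carbon. The closest known reaction type is the Lewis-acid-mediated α-tert-alkylation of silyl enol ethers by tertiary alkyl halides or ethers (the SN1 variant of the Mukaiyama alkylation), here run intramolecularly. Ring A closes in a formally 6-(enolendo)-exo-tet mode, which is feasible because the electrophile is a free planar cation and not a centre that needs backside attack. No new stereocentre survives: the spiro centre is untouched, and the silyloxy-bearing carbon of 16 (an epimer mixture) becomes sp2 when 16 loses silanol under TiCl4 and aqueous acid to give the conjugated enone. The step needs ionisation at the methyl ether and not at the tertiary silyl ether (secured by the much higher Lewis basicity of the alkyl ether oxygen), C- over O-alkylation (carbon is the soft terminus of the enol ether, and an O-alkylated enol ether would re-ionise under TiCl4), and capture faster than a 1,2-shift toward the quaternary neighbour (helped by the intramolecular six-membered capture, the gem-dialkyl effect of the fully substituted chain and the lack of any cation-stabilising group on the neighbouring carbon). The tetrasubstituted bromoalkene of ring B is too electron-poor and too badly placed to compete as a π-nucleophile.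

Step 11
Reactants: 17 (6R)-8-bromo-1,5,5,9-tetramethylspiro[5.5]undeca-1,8-dien-3-one
Product: 19 (4S,6S)-4,8-dibromo-1,5,5,9-tetramethylspiro[5.5]undeca-1,8-dien-3-one, via silyl dienol ether 18 (not isolated)
Conditions: LiN(iPr)2, THF, −78 °C; Me3SiCl; then N-bromosuccinimide, THF, −78 → 0 °C; then DBU (0.2 equiv), CH2Cl2, 23 °C
Reagents that add atoms: N-bromosuccinimide, O=C1CCC(=O)N1Br; chlorotrimethylsilane, C[Si](C)(C)Cl (silyl group present only in 18)
Why: Kinetic α'-deprotonation of the enone (cross-conjugated dienolate, as with isophorone-type enones) and α'-bromination of its silyl dienol ether, followed by base equilibration of the epimerisable C-4 centre; the 4S epimer should predominate because it alone has bromine equatorial in the ring A half-chair that keeps the C-1 methyl over sp2 C-8 and away from the axial hydrogen on C-10, and neither elimination (C-5 is quaternary) nor Favorskii rearrangement (the other α-carbon is sp2) is open.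

Step 12
Reactants: 19 (4S,6S)-4,8-dibromo-1,5,5,9-tetramethylspiro[5.5]undeca-1,8-dien-3-one
Product: 20 (3R,4S,6S)-4,8-dibromo-1,5,5,9-tetramethylspiro[5.5]undeca-1,8-dien-3-ol
Conditions: iBu2AlH (DIBAL-H), CH2Cl2, −78 °C; aq. Rochelle salt
Reagents that add atoms: none
Why: 1,2-Reduction of the enone carbonyl, with hydride expected from the face opposite the axial C-5 methyl (equatorial attack) to give the axial 3R alcohol cis to the equatorial bromine; the neopentyl C–Br bond is not displaced by the aluminium hydride.

Step 13
Reactants: 20 (3R,4S,6S)-4,8-dibromo-1,5,5,9-tetramethylspiro[5.5]undeca-1,8-dien-3-ol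
Product: 21 (3S,4S,6S)-4,8-dibromo-1,5,5,9-tetramethylspiro[5.5]undeca-1,8-dien-3-yl 4-nitrobenzoate
Conditions: 4-nitrobenzoic acid, PPh3, diisopropyl azodicarboxylate, THF, 0 → 23 °C
Reagents that add atoms: 4-nitrobenzoic acid, O=C(O)c1ccc(cc1)[N+](=O)[O-]
Why: Mitsunobu reaction, in which SN2 displacement of the axial oxyphosphonium group by the carboxylate inverts C-3 to 3S (equatorial, trans to bromine); an ionised allylic pathway should be steered to the same face by the neighbouring bromine.

Step 14
Reactants: 21 (3S,4S,6S)-4,8-dibromo-1,5,5,9-tetramethylspiro[5.5]undeca-1,8-dien-3-yl 4-nitrobenzoate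
Product: 22 (3S,4S,6S)-4,8-dibromo-1,5,5,9-tetramethylspiro[5.5]undeca-1,8-dien-3-ol
Conditions: K2CO3, MeOH, 0 °C
Reagents that add atoms: none
Why: Transesterification of the activated ester by acyl–oxygen cleavage keeps the C-3 configuration, and the trans-diequatorial bromohydrin cannot easily reach the diaxial geometry needed for epoxide closure under these mild conditions.

**Compound list**

1 | 1,4-dioxaspiro[4.5]decane-8-carbonitrile | N#CC1CCC2(CC1)OCCO2 | starting material
2 | acetone | CC(C)=O | starting material
3 | 8-(2-hydroxypropan-2-yl)-1,4-dioxaspiro[4.5]decane-8-carbonitrile | CC(C)(O)C1(C#N)CCC2(CC1)OCCO2 | intermediate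
4 | 8-(2-methoxypropan-2-yl)-1,4-dioxaspiro[4.5]decane-8-carbonitrile | COC(C)(C)C1(C#N)CCC2(CC1)OCCO2 | intermediate
5 | 1-(2-methoxypropan-2-yl)-4-oxocyclohexane-1-carbonitrile | COC(C)(C)C1(C#N)CCC(=O)CC1 | intermediate
6 | (1S)-1-(2-methoxypropan-2-yl)-4-(trimethylsilyloxy)cyclohex-3-ene-1-carbonitrile | COC(C)(C)[C@@]1(C#N)CCC(O[Si](C)(C)C)=CC1 | intermediate
7 | (1S,3R)-3-bromo-1-(2-methoxypropan-2-yl)-4-oxocyclohexane-1-carbonitrile | COC(C)(C)[C@@]1(C#N)CCC(=O)[C@H](Br)C1 | intermediate
8 | (4S)-2-bromo-4-cyano-4-(2-methoxypropan-2-yl)cyclohex-1-en-1-yl trifluoromethanesulfonate | COC(C)(C)[C@@]1(C#N)CCC(OS(=O)(=O)C(F)(F)F)=C(Br)C1 | intermediate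
9 | (1S)-3-bromo-1-(2-methoxypropan-2-yl)-4-methylcyclohex-3-ene-1-carbonitrile | COC(C)(C)[C@@]1(C#N)CCC(C)=C(Br)C1 | intermediate
10 | N-lithio ketimine of 11 | COC(C)(C)[C@@]1(C(C)=N[Li])CCC(C)=C(Br)C1 | intermediate
11 | 1-[(1R)-3-bromo-1-(2-methoxypropan-2-yl)-4-methylcyclohex-3-en-1-yl]ethan-1-one | COC(C)(C)[C@@]1(C(C)=O)CCC(C)=C(Br)C1 | intermediate
12 | 2-methylallylmagnesium chloride | CC(=C)C[Mg]Cl | starting material
13 | 2-[(1S)-3-bromo-1-(2-methoxypropan-2-yl)-4-methylcyclohex-3-en-1-yl]-4-methylpent-4-en-2-ol (both C-2 epimers) | COC(C)(C)[C@@]1(C(C)(O)CC(C)=C)CCC(C)=C(Br)C1 | intermediate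
14 | 4-[(1S)-3-bromo-1-(2-methoxypropan-2-yl)-4-methylcyclohex-3-en-1-yl]-4-hydroxypentan-2-one (both C-4 epimers) | COC(C)(C)[C@@]1(C(C)(O)CC(C)=O)CCC(C)=C(Br)C1 | intermediate
15 | (4R)-2-bromo-4-[2,4-bis(trimethylsilyloxy)pent-4-en-2-yl]-4-(2-methoxypropan-2-yl)-1-methylcyclohex-1-ene | COC(C)(C)[C@@]1(C(C)(O[Si](C)(C)C)CC(=C)O[Si](C)(C)C)CCC(C)=C(Br)C1 | intermediate
16 | (6R)-8-bromo-1,5,5,9-tetramethyl-1-(trimethylsilyloxy)spiro[5.5]undec-8-en-3-one (both C-1 epimers) | CC1(O[Si](C)(C)C)CC(=O)CC(C)(C)[C@]12CCC(C)=C(Br)C2 | intermediate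
17 | (6R)-8-bromo-1,5,5,9-tetramethylspiro[5.5]undeca-1,8-dien-3-one | CC1=CC(=O)CC(C)(C)[C@]12CCC(C)=C(Br)C2 | intermediate
18 | (6S)-8-bromo-1,5,5,9-tetramethyl-3-(trimethylsilyloxy)spiro[5.5]undeca-1,3,8-triene | CC1=CC(O[Si](C)(C)C)=CC(C)(C)[C@]12CCC(C)=C(Br)C2 | intermediate
19 | (4S,6S)-4,8-dibromo-1,5,5,9-tetramethylspiro[5.5]undeca-1,8-dien-3-one | CC1=CC(=O)[C@@H](Br)C(C)(C)[C@]12CCC(C)=C(Br)C2 | intermediate
20 | (3R,4S,6S)-4,8-dibromo-1,5,5,9-tetramethylspiro[5.5]undeca-1,8-dien-3-ol | CC1=C[C@@H](O)[C@@H](Br)C(C)(C)[C@]12CCC(C)=C(Br)C2 | intermediate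
21 | (3S,4S,6S)-4,8-dibromo-1,5,5,9-tetramethylspiro[5.5]undeca-1,8-dien-3-yl 4-nitrobenzoate | CC1=C[C@H](OC(=O)c3ccc(cc3)[N+](=O)[O-])[C@@H](Br)C(C)(C)[C@]12CCC(C)=C(Br)C2 | intermediate
22 | (3S,4S,6S)-4,8-dibromo-1,5,5,9-tetramethylspiro[5.5]undeca-1,8-dien-3-ol | CC1=C[C@H](O)[C@@H](Br)C(C)(C)[C@]12CCC(C)=C(Br)C2 | target

**Step count**

Total: 14 steps. Longest linear sequence: 14 steps (fully linear from 1).

**Steps most likely to fail**

Step 10. The tertiary cation could undergo a 1,2-shift toward the quaternary neighbour before it is captured, the tertiary silyl ether could ionise first, or oxygen could be alkylated without reversal. The fallback sets out from 9 and returns at 17. It moves the cation chemistry to the stage where the quaternary carbon carries the nitrile (no shift can then give a stabilised cation) and closes ring A through a different bond. 9 is treated with 2-(trimethylsilyloxy)propene and TiCl4 (CH2Cl2, −78 → −20 °C) to give keto nitrile F1. LiN(iPr)2 (THF, −78 → 23 °C) forms the methyl ketone enolate, which adds to the nitrile (Thorpe–Ziegler-type closure) to give enaminone F2. Aqueous HCl hydrolyses it to dione F3. MeOH with catalytic TsOH gives the vinylogous ester F4, with the methoxy group on the less hindered side. MeLi/CeCl3 followed by aqueous HCl (Stork–Danheiser transposition) then gives 17.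

Step 4. The chiral amide might discriminate poorly between the two enantiotopic α-methylene groups, or the information could be eroded by acid-induced migration of bromine to the other α-carbon. The fallback sets out from 5 and returns at 8. Dehydrogenation with 2-iodoxybenzoic acid (DMSO, 70 °C) gives dienone F5. An ene-reductase of the Old Yellow Enzyme family (NADPH recycling with glucose and glucose dehydrogenase) reduces one of the two enantiotopic C=C bonds to give enone F6; the enzyme is chosen by screening for the 1S product. Br2 then Et3N gives bromo enone F7. Conjugate reduction with LiBH(s-Bu)3 and trapping of the bromo enolate with the triflimide reagent of step 5 gives 8.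

Step 11. The thermodynamic bias between the two C-4 epimers, which rests on a conformational effect of the remote spiro centre, might be too small. The fallback sets out from 19 (as the epimer mixture) and returns at 20. Asymmetric transfer hydrogenation under dynamic kinetic resolution conditions, with RuCl(p-cymene)[(S,S)-TsDPEN] in HCO2H/Et3N, lets the α-bromo ketone epimerise through its enol while the catalyst reduces only the matched epimer. The cis-bromohydrin 20 should then form with both C-3 and C-4 set by the catalyst; the antipodal catalyst is used if the sense is opposite. No new compound is made.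

**Further compounds**

F1 | step 10 | (1R)-3-bromo-4-methyl-1-(2-methyl-4-oxopentan-2-yl)cyclohex-3-ene-1-carbonitrile | CC(=O)CC(C)(C)[C@@]1(C#N)CCC(C)=C(Br)C1
F2 | step 10 | (6R)-1-amino-8-bromo-5,5,9-trimethylspiro[5.5]undeca-1,8-dien-3-one | NC1=CC(=O)CC(C)(C)[C@]12CCC(C)=C(Br)C2
F3 | step 10 | (6R)-8-bromo-5,5,9-trimethylspiro[5.5]undec-8-ene-1,3-dione | O=C1CC(=O)CC(C)(C)[C@]12CCC(C)=C(Br)C2
F4 | step 10 | (6R)-8-bromo-3-methoxy-5,5,9-trimethylspiro[5.5]undeca-2,8-dien-1-one | O=C1C=C(OC)CC(C)(C)[C@]12CCC(C)=C(Br)C2
F5 | step 4 | 1-(2-methoxypropan-2-yl)-4-oxocyclohexa-2,5-diene-1-carbonitrile | COC(C)(C)C1(C#N)C=CC(=O)C=C1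
F6 | step 4 | (1S)-1-(2-methoxypropan-2-yl)-4-oxocyclohex-2-ene-1-carbonitrile | COC(C)(C)[C@@]1(C#N)CCC(=O)C=C1
F7 | step 4 | (1S)-3-bromo-1-(2-methoxypropan-2-yl)-4-oxocyclohex-2-ene-1-carbonitrile | COC(C)(C)[C@@]1(C#N)CCC(=O)C(Br)=C1
F0 | step 11 | none | none
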